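## Retrosynthetic overview

1. Target 24 ⇐ silyl ether 23 (fluoride desilylation). 23 ⇐ aldehyde 14 + arylboronic acid 22: the C7–aryl bond and the C7 carbinol centre are made together in a rhodium-catalysed, ligand-controlled 1,2-arylation.
2. 14 ⇐ ethyl (S)-lactate + phenol 10: Mitsunobu inversion makes the C8–O–aryl ether and fixes 8R; half-reduction then gives the aldehyde.
3. 10 ⇐ resorcinol: methylation, C2 lithiation/oxidation, O-allylation, para-Claisen rearrangement.
4. 22 ⇐ catechol: methylation, C3 lithiation/oxidation, TIPS protection, iridium-catalysed C–H borylation at the only unhindered C–H, pinacol removal.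
5. No ring is constructed. Ring B (from resorcinol) is elaborated in the longer branch, ring A (from catechol) in the parallel branch, and the two are joined in step 12.

Numbering used below: C7 is the carbinol carbon, C8 the aryloxy-bearing carbon. The target is (7R,8R), the threo series.

Definition: L1 = 2,5-bis(3,5-di-tert-butyl-4-methoxyphenyl)bicyclo[2.2.2]octa-2,5-diene. The ligand antipode used is the one that delivers the aryl group to the Re face of the formyl group of 14; it would be identified in a model run.

## Route

Step 1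
Reactants: 1 resorcinol
Product: 2 1,3-dimethoxybenzene
Conditions: MeI (2.5 equiv), K2CO3, acetone, reflux
Reagents that add atoms: iodomethane, CI
Why: Williamson ether synthesis; both phenoxides are methylated by SN2 on MeI, and no stereocentre is involved.

Step 2
Reactants: 2 1,3-dimethoxybenzene
Product: 5 2,6-dimethoxyphenol, via (2,6-dimethoxyphenyl)lithium 3 (not isolated), via dimethyl (2,6-dimethoxyphenyl)boronate 4 (not isolated)
Conditions: n-BuLi, THF, 0 °C to rt; B(OMe)3, −78 °C to rt; AcOH, 30% aq. H2O2, 0 °C to rt
Reagents that add atoms: hydrogen peroxide, OO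
Why: Directed ortho-metalation occurs at C2, which is flanked by both methoxy groups; borate trapping and peroxide oxidation (1,2-aryl shift from B to O) give the phenol.

Step 3
Reactants: 5 2,6-dimethoxyphenol; 6 allyl bromide (3-bromoprop-1-ene)
Product: 7 2-(allyloxy)-1,3-dimethoxybenzene
Conditions: K2CO3, acetone, reflux
Reagents that add atoms: none
Why: Williamson etherification; the phenoxide displaces bromide from the unhindered primary allylic halide by SN2.

Step 4
Reactants: 7 2-(allyloxy)-1,3-dimethoxybenzene
Product: 10 4-allyl-2,6-dimethoxyphenol, via 6-allyl-2,6-dimethoxycyclohexa-2,4-dien-1-one 8 (not isolated), via 4-allyl-2,6-dimethoxycyclohexa-2,5-dien-1-one 9 (not isolated)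
Conditions: N,N-diethylaniline, 200 °C, Ar
Reagents that add atoms: none
Why: para-Claisen rearrangement; with both ortho positions blocked, the [3,3] ortho-dienone relays the allyl group by a Cope [3,3] shift to C4, and tautomerisation restores the arene.

Step 5
Reactants: 10 4-allyl-2,6-dimethoxyphenol; 11 ethyl (S)-lactate
Product: 12 ethyl (2R)-2-(4-allyl-2,6-dimethoxyphenoxy)propanoate
Conditions: PPh3, DIAD, THF, 0 °C to rt
Reagents that add atoms: none
Why: Mitsunobu reaction; the phenoxide displaces the alkoxyphosphonium of the lactate by SN2 with clean inversion, so the S carbinol becomes the 8R aryl ether.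

Step 6
Reactants: 12 ethyl (2R)-2-(4-allyl-2,6-dimethoxyphenoxy)propanoate
Product: 14 (2R)-2-(4-allyl-2,6-dimethoxyphenoxy)propanal, via diisobutylaluminium hemiacetal 13 (not isolated)
Conditions: i-Bu2AlH (1.1 equiv), CH2Cl2, −78 °C; MeOH, then aq. KNaC4H4O6; crude aldehyde used the same day
Reagents that add atoms: none
Why: DIBAL half-reduction; the tetrahedral aluminium hemiacetal, stabilised by the α-aryloxy oxygen, survives at −78 °C and releases the aldehyde only on work-up, leaving C8 untouched.

Step 7
Reactants: 15 catechol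
Product: 16 1,2-dimethoxybenzene (veratrole)
Conditions: MeI (2.5 equiv), K2CO3, acetone, reflux
Reagents that add atoms: iodomethane, CI
Why: Williamson ether synthesis; double SN2 O-methylation.

Step 8
Reactants: 16 1,2-dimethoxybenzene
Product: 19 2,3-dimethoxyphenol, via (2,3-dimethoxyphenyl)lithium 17 (not isolated), via dimethyl (2,3-dimethoxyphenyl)boronate 18 (not isolated)
Conditions: n-BuLi, TMEDA, Et2O, 0 °C to rt; B(OMe)3, −78 °C to rt; AcOH, 30% aq. H2O2, 0 °C to rt
Reagents that add atoms: hydrogen peroxide, OO
Why: Directed ortho-metalation of veratrole at C3, borate trapping and boronate oxidation give the phenol with the two methyl ethers already differentiated from the free hydroxyl.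

Step 9
Reactants: 19 2,3-dimethoxyphenol
Product: 20 (2,3-dimethoxyphenoxy)triisopropylsilane
Conditions: TIPSCl, imidazole, DMF, rt
Reagents that add atoms: triisopropylsilyl chloride, CC(C)[Si](Cl)(C(C)C)C(C)C
Why: Imidazole-promoted O-silylation; the bulky silyl ether masks the phenol and sterically shields the neighbouring C–H for the next step.

Step 10
Reactants: 20 (2,3-dimethoxyphenoxy)triisopropylsilane
Product: 21 2-[3,4-dimethoxy-5-(triisopropylsilyloxy)phenyl]-4,4,5,5-tetramethyl-1,3,2-dioxaborolane
Conditions: [Ir(OMe)(cod)]2 (1.5 mol %), 4,4'-di-tert-butyl-2,2'-bipyridine (3 mol %), B2pin2 (1.0 equiv), THF, 80 °C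
Reagents that add atoms: bis(pinacolato)diboron, CC1(C)OB(OC1(C)C)B1OC(C)(C)C(C)(C)O1
Why: Iridium-catalysed aromatic C–H borylation through a tris(boryl) complex of trivalent iridium is sterically governed, so it occurs only at C5, the one C–H with no ortho substituent.

Step 11
Reactants: 21 2-[3,4-dimethoxy-5-(triisopropylsilyloxy)phenyl]-4,4,5,5-tetramethyl-1,3,2-dioxaborolane
Product: 22 [3,4-dimethoxy-5-(triisopropylsilyloxy)phenyl]boronic acid
Conditions: NaIO4, NH4OAc, acetone/H2O, rt
Reagents that add atoms: water, O
Why: Oxidative pinacol cleavage: periodate destroys the diol and drives boronate hydrolysis, giving the free boronic acid that transmetalates to a hydroxo-rhodium complex at room temperature without added base.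

Step 12
Reactants: 14 (2R)-2-(4-allyl-2,6-dimethoxyphenoxy)propanal; 22 [3,4-dimethoxy-5-(triisopropylsilyloxy)phenyl]boronic acid (1.5 equiv)
Product: 23 (1R,2R)-2-(4-allyl-2,6-dimethoxyphenoxy)-1-[3,4-dimethoxy-5-(triisopropylsilyloxy)phenyl]propan-1-ol
Conditions: [Rh(OH)(L1)]2 (2.5 mol %, with the L1 antipode that gives the 7R alcohol), 1,4-dioxane/H2O 10:1, no added base, 20 °C; chromatography to remove any 7S (erythro) isomer
Reagents that add atoms: none
Why: Proposed new method: the hydroxo-rhodium complex of the bulky C2-symmetric diene transmetalates with 22 to an aryl–rhodium species (monovalent rhodium throughout), the electrophilic α-aryloxy aldehyde binds and undergoes 1,2-migratory insertion through a four-centred transition state in which the ligand's aryl wings leave only the Re face of the formyl group open, and water releases the carbinol and regenerates Rh–OH; Re-face aryl delivery sets C7 as R (threo to the untouched 8R centre) against the weak Felkin–Anh bias of a substrate whose α-substituents are only H and CH3, while the base-free room-temperature conditions keep C8 from epimerising; the closest known reaction type is the rhodium/chiral-diene-catalysed enantioselective 1,2-addition of arylboronic acids to simple achiral aldehydes, not yet shown to overrule substrate control in an enolisable α-aryloxy aldehyde.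

Step 13
Reactants: 23 (1R,2R)-2-(4-allyl-2,6-dimethoxyphenoxy)-1-[3,4-dimethoxy-5-(triisopropylsilyloxy)phenyl]propan-1-ol
Product: 24 (1R,2R)-2-(4-allyl-2,6-dimethoxyphenoxy)-1-(3-hydroxy-4,5-dimethoxyphenyl)propan-1-ol (CNP0144691.1)
Conditions: n-Bu4NF, AcOH, THF, 0 °C
Reagents that add atoms: none
Why: Fluoride-mediated desilylation (Si–F bond formation) frees the phenol; buffered conditions leave the allyl group, the methyl ethers, the alkyl aryl ether and both stereocentres untouched.

## Compound list

1 | resorcinol | Oc1cccc(O)c1 | starting material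
2 | 1,3-dimethoxybenzene | COc1cccc(OC)c1 | intermediate
3 | (2,6-dimethoxyphenyl)lithium | [Li]c1c(OC)cccc1OC | intermediate
4 | dimethyl (2,6-dimethoxyphenyl)boronate | COB(OC)c1c(OC)cccc1OC | intermediate
5 | 2,6-dimethoxyphenol | COc1cccc(OC)c1O | intermediate
6 | allyl bromide | C=CCBr | starting material
7 | 2-(allyloxy)-1,3-dimethoxybenzene | C=CCOc1c(OC)cccc1OC | intermediate
8 | 6-allyl-2,6-dimethoxycyclohexa-2,4-dien-1-one (racemic) | C=CCC1(OC)C=CC=C(OC)C1=O | intermediate
9 | 4-allyl-2,6-dimethoxycyclohexa-2,5-dien-1-one | C=CCC1C=C(OC)C(=O)C(OC)=C1 | intermediate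
10 | 4-allyl-2,6-dimethoxyphenol | C=CCc1cc(OC)c(O)c(OC)c1 | intermediate
11 | ethyl (S)-lactate | C[C@H](O)C(=O)OCC | starting material
12 | ethyl (2R)-2-(4-allyl-2,6-dimethoxyphenoxy)propanoate | C=CCc1cc(OC)c(O[C@H](C)C(=O)OCC)c(OC)c1 | intermediate
13 | diisobutylaluminium hemiacetal of 12 (2R; hemiacetal carbon unassigned) | C=CCc1cc(OC)c(O[C@H](C)C(OCC)O[Al](CC(C)C)CC(C)C)c(OC)c1 | intermediate
14 | (2R)-2-(4-allyl-2,6-dimethoxyphenoxy)propanal | C=CCc1cc(OC)c(O[C@H](C)C=O)c(OC)c1 | intermediate
15 | catechol | Oc1ccccc1O | starting material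
16 | 1,2-dimethoxybenzene | COc1ccccc1OC | intermediate
17 | (2,3-dimethoxyphenyl)lithium | [Li]c1cccc(OC)c1OC | intermediate
18 | dimethyl (2,3-dimethoxyphenyl)boronate | COB(OC)c1cccc(OC)c1OC | intermediate
19 | 2,3-dimethoxyphenol | COc1cccc(O)c1OC | intermediate
20 | (2,3-dimethoxyphenoxy)triisopropylsilane | COc1cccc(O[Si](C(C)C)(C(C)C)C(C)C)c1OC | intermediate
21 | 2-[3,4-dimethoxy-5-(triisopropylsilyloxy)phenyl]-4,4,5,5-tetramethyl-1,3,2-dioxaborolane | COc1cc(B2OC(C)(C)C(C)(C)O2)cc(O[Si](C(C)C)(C(C)C)C(C)C)c1OC | intermediate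
22 | [3,4-dimethoxy-5-(triisopropylsilyloxy)phenyl]boronic acid | COc1cc(B(O)O)cc(O[Si](C(C)C)(C(C)C)C(C)C)c1OC | intermediate
23 | (1R,2R)-2-(4-allyl-2,6-dimethoxyphenoxy)-1-[3,4-dimethoxy-5-(triisopropylsilyloxy)phenyl]propan-1-ol | C=CCc1cc(OC)c(O[C@H](C)[C@H](O)c2cc(O[Si](C(C)C)(C(C)C)C(C)C)c(OC)c(OC)c2)c(OC)c1 | intermediate
24 | (1R,2R)-2-(4-allyl-2,6-dimethoxyphenoxy)-1-(3-hydroxy-4,5-dimethoxyphenyl)propan-1-ol | C=CCc1cc(OC)c(O[C@H](C)[C@H](O)c2cc(O)c(OC)c(OC)c2)c(OC)c1 | target

## Step count and risks

Total step count: 13. Longest linear sequence: 8 steps (steps 1–6, 12 and 13, from resorcinol). The ring A branch from catechol is 5 steps (steps 7–11).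

Steps most likely to fail:

Step 12 (the proposed new arylation). The Felkin–Anh preference of 14 favours Si-face attack, which gives the erythro isomer, so the ligand must overrule it. Aldehyde 14 can also epimerise, and 22 can protodeboronate. The fallback uses known chemistry, sets out from ester 12 and boronic acid 22, and comes back at 23. Ester 12 is treated with Me2AlS(C6H4Me-4), made from AlMe3 and 4-methylbenzenethiol in CH2Cl2 at 0 °C to rt, to give S-(4-methylphenyl) (2R)-2-(4-allyl-2,6-dimethoxyphenoxy)propanethioate F1. A base-free Liebeskind–Srogl coupling of F1 with 22 (Pd2(dba)3, P(2-furyl)3, Cu(O2CC4H3S), THF, 50 °C) gives (2R)-2-(4-allyl-2,6-dimethoxyphenoxy)-1-[3,4-dimethoxy-5-(triisopropylsilyloxy)phenyl]propan-1-one F2 without touching C8. Reduction of F2 with a non-chelating hydride (n-Bu4NBH4, CH2Cl2, −40 °C) is Felkin–Anh controlled, which in the ketone series leads to the threo (7R,8R) alcohol 23.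

Step 6 (half-reduction). Over-reduction to the alcohol, or epimerisation of the labile α-aryloxy aldehyde on work-up, would erode yield or optical purity. The fallback sets out from 12 and comes back at 14. Full reduction with LiAlH4 in THF at 0 °C gives (2R)-2-(4-allyl-2,6-dimethoxyphenoxy)propan-1-ol F3, a stable and storable compound. F3 is oxidised just before use with Dess–Martin periodinane (NaHCO3-buffered CH2Cl2, 0 °C) to aldehyde 14.

Step 5 (Mitsunobu with a doubly ortho-substituted phenol). Slow phenoxide attack can lead to hydrazide alkylation or elimination to ethyl acrylate. The fallback sets out from 10 and 11 and comes back at 12. Lactate 11 is converted with Tf2O and 2,6-lutidine (CH2Cl2, −78 °C) into ethyl (2S)-2-(trifluoromethylsulfonyloxy)propanoate F4. The potassium phenoxide of 10 (K2CO3, MeCN, −20 °C to rt) displaces the triflate of F4 by SN2 with inversion to give the same 2R ester 12.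

## Further compounds

F1 | step 12 | S-(4-methylphenyl) (2R)-2-(4-allyl-2,6-dimethoxyphenoxy)propanethioate | C=CCc1cc(OC)c(O[C@H](C)C(=O)Sc2ccc(C)cc2)c(OC)c1
F2 | step 12 | (2R)-2-(4-allyl-2,6-dimethoxyphenoxy)-1-[3,4-dimethoxy-5-(triisopropylsilyloxy)phenyl]propan-1-one | C=CCc1cc(OC)c(O[C@H](C)C(=O)c2cc(O[Si](C(C)C)(C(C)C)C(C)C)c(OC)c(OC)c2)c(OC)c1
F3 | step 6 | (2R)-2-(4-allyl-2,6-dimethoxyphenoxy)propan-1-ol | C=CCc1cc(OC)c(O[C@H](C)CO)c(OC)c1
F4 | step 5 | ethyl (2S)-2-(trifluoromethylsulfonyloxy)propanoate | C[C@H](OS(=O)(=O)C(F)(F)F)C(=O)OCC
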